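**Plan**
- Ring numbering of the target: C1 bears the side chain, C2 the two methyls, C3 the hydroxyl, C4 and C5 are CH2, C6 bears the exocyclic methylene. The retrosynthesis cuts, in order: the allyl aryl ether C–O; the C6=CH2/C1–H pair (back to a ring C1=C6 olefin with CH2OH on C6); the C1–CH2 side-chain bond (back to an enol triflate at C1); and last the ring bonds C5–C6 and C2–C3.
- Enabling feature: with C1 as a ketone carbon and the exocyclic carbon as an ester, C6 and C2 are the two α-carbons of methyl isobutyrylacetate, and C5–C4–C3(O) is acrolein. The carbinol C3 beside quaternary C2 is an aldol unit that cannot dehydrate.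
- Forward: the carbocycle arises first, in one flask, by Michael addition (C5–C6) then aldol closure (C2–C3). Then follow enol triflate formation, C3 oxidation and asymmetric reduction, B-alkyl Suzuki–Miyaura coupling of the side chain, ester reduction, reductive 1,3-transposition, desilylation and Mitsunobu etherification with isofraxidin.
- Stereochemistry: C3 (R) comes from a Corey–Bakshi–Shibata reduction (catalyst control). C1 (S) comes from suprafacial hydrogen delivery in the diazene retro-ene step (substrate control by C2 and C3). The (E)-olefin is bought with (2E)-3-methylpent-2-en-4-yn-1-ol and is never touched.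

Key step: step 1

Remark: 4 and 5 are carried as racemates (4 also as a diastereomer mixture with its enol form). This does not matter, because C6 is sp2 from step 2 on and C3 is flattened in step 3 and reset in step 4. TBDPS = tert-butyldiphenylsilyl.

Step 1
Reactants: 1 methyl 4-methyl-3-oxopentanoate; 2 acrolein (prop-2-enal)
Product: 4 methyl 4-hydroxy-3,3-dimethyl-2-oxocyclohexane-1-carboxylate (racemic diastereomer mixture), via Michael adduct 3 (not isolated)
Conditions: Et3N (5 mol %), toluene, 0 °C, slow addition of 2 (1.05 equiv); then p-TsOH·H2O (15 mol %), 23 °C, same flask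
Reagents that add atoms: none
Why: Et3N generates the β-keto ester enolate, whose α-carbon (future C6) adds to the β-carbon of acrolein (future C5) in a Michael addition to give keto aldehyde 3, and acid then enolises the ketone towards the isopropyl carbon (future C2), whose tetrasubstituted enol adds to the pendant aldehyde carbon (future C3) in an intramolecular aldol addition. The closest known reaction type is the Robinson-type Michael/aldol [3+3] annulation of β-keto esters with enals, as in cyclohexenone carboxylates from acetoacetates and bicyclic ketols from cyclic β-keto esters and acrolein. The six-membered ring closes in a 6-(enolendo)-exo-trig mode. C3 and C6 are formed without control, on purpose, because C6 becomes sp2 in step 2 and C3 is erased in step 3 and reset by the catalyst in step 4. The step needs mono-addition and one single closure: slow addition of acrolein at 0 °C should keep adduct 3 from adding a second acrolein, every other enol/carbonyl pairing in 3 would close a four-membered ring, and the quaternary C2 blocks dehydration, so the ketol is the end point.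

Step 2
Reactants: 4 methyl 4-hydroxy-3,3-dimethyl-2-oxocyclohexane-1-carboxylate
Product: 5 methyl 4-hydroxy-3,3-dimethyl-2-{[(trifluoromethyl)sulfonyl]oxy}cyclohex-1-ene-1-carboxylate (racemic)
Conditions: NaH (1.05 equiv), THF, 0 °C; then N-(5-chloropyridin-2-yl)bis(trifluoromethanesulfonimide), 0 → 23 °C
Reagents that add atoms: N-(5-chloropyridin-2-yl)bis(trifluoromethanesulfonimide), FC(F)(F)S(=O)(=O)N(c1ccc(Cl)cn1)S(=O)(=O)C(F)(F)F
Why: One equivalent of NaH should deprotonate only the β-keto ester (far more acidic than the neopentyl alcohol), and O-sulfonylation of the chelated enolate (enol triflate formation) fixes the C1=C6 double bond and makes C1 a cross-coupling site without setting a stereocentre.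

Step 3
Reactants: 5 methyl 4-hydroxy-3,3-dimethyl-2-{[(trifluoromethyl)sulfonyl]oxy}cyclohex-1-ene-1-carboxylate
Product: 6 methyl 3,3-dimethyl-4-oxo-2-{[(trifluoromethyl)sulfonyl]oxy}cyclohex-1-ene-1-carboxylate
Conditions: Dess–Martin periodinane, CH2Cl2, 23 °C
Reagents that add atoms: none
Why: Dess–Martin oxidation of the hindered secondary alcohol removes the uncontrolled C3 stereocentre and should give an achiral ketone that cannot conjugate (quaternary C2 lies between it and the olefin), a good substrate for reagent-controlled reduction.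

Step 4
Reactants: 6 methyl 3,3-dimethyl-4-oxo-2-{[(trifluoromethyl)sulfonyl]oxy}cyclohex-1-ene-1-carboxylate
Product: 7 methyl (4R)-4-hydroxy-3,3-dimethyl-2-{[(trifluoromethyl)sulfonyl]oxy}cyclohex-1-ene-1-carboxylate
Conditions: (S)-2-methyl-CBS-oxazaborolidine (10 mol %), BH3·SMe2 (0.7 equiv), THF, −20 °C; aqueous work-up
Reagents that add atoms: none
Why: Corey–Bakshi–Shibata reduction: the ketone is flanked by quaternary C2 (large) and the C4 methylene (small), so the (S)-oxazaborolidine–borane complex should deliver hydride to the face that gives the (R)-carbinol, while the enoate and the triflate stay inert.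

Step 5
Reactants: 8 (2E)-3-methylpent-2-en-4-yn-1-ol
Product: 9 tert-butyl{[(2E)-3-methylpent-2-en-4-yn-1-yl]oxy}diphenylsilane
Conditions: TBDPSCl, imidazole, CH2Cl2, 0 → 23 °C
Reagents that add atoms: tert-butyl(chloro)diphenylsilane, CC(C)(C)[Si](Cl)(c1ccccc1)c1ccccc1
Why: Standard silylation of the primary allylic alcohol masks the future ether oxygen through the borane, hydride and Mitsunobu steps and leaves the (E)-olefin untouched.

Step 6
Reactants: 9 tert-butyl{[(2E)-3-methylpent-2-en-4-yn-1-yl]oxy}diphenylsilane
Product: 10 tert-butyl{[(2E)-3-methylpenta-2,4-dien-1-yl]oxy}diphenylsilane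
Conditions: H2 (1 atm), Pd/CaCO3 poisoned with Pb(OAc)2, quinoline, hexane/EtOAc, 23 °C, stopped after one equivalent of H2
Reagents that add atoms: none
Why: Lindlar-type semihydrogenation should reduce the terminal alkyne to the vinyl group and stop there, leaving the trisubstituted (E)-olefin and its geometry intact.

Step 7
Reactants: 10 tert-butyl{[(2E)-3-methylpenta-2,4-dien-1-yl]oxy}diphenylsilane; 7 methyl (4R)-4-hydroxy-3,3-dimethyl-2-{[(trifluoromethyl)sulfonyl]oxy}cyclohex-1-ene-1-carboxylate
Product: 12 methyl (4R)-2-[(3E)-5-(TBDPSO)-3-methylpent-3-en-1-yl]-4-hydroxy-3,3-dimethylcyclohex-1-ene-1-carboxylate, via alkylborane 11 (not isolated)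
Conditions: 9-BBN, THF, 0 → 23 °C on 10; then 7, Pd(dppf)Cl2 (5 mol %), K3PO4 (3 M aq.), DMF, 23 → 50 °C
Reagents that add atoms: none
Why: 9-BBN should hydroborate the monosubstituted terminus of the diene anti-Markovnikov to the homoallylic borane, which undergoes B-alkyl Suzuki–Miyaura coupling with the electron-poor enol triflate (free hydroxyl tolerated) with retention of the (E)-olefin and without a new stereocentre.

Step 8
Reactants: 12 methyl (4R)-2-[(3E)-5-(TBDPSO)-3-methylpent-3-en-1-yl]-4-hydroxy-3,3-dimethylcyclohex-1-ene-1-carboxylate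
Product: 13 (1R)-3-[(3E)-5-(TBDPSO)-3-methylpent-3-en-1-yl]-4-(hydroxymethyl)-2,2-dimethylcyclohex-3-en-1-ol
Conditions: i-Bu2AlH (4 equiv), CH2Cl2, −78 → 0 °C; aqueous potassium sodium tartrate
Reagents that add atoms: none
Why: 1,2-Reduction of the conjugated ester with i-Bu2AlH should give the primary allylic alcohol without touching the olefins, the silyl ether or the C3 stereocentre.

Step 9
Reactants: 13 (1R)-3-[(3E)-5-(TBDPSO)-3-methylpent-3-en-1-yl]-4-(hydroxymethyl)-2,2-dimethylcyclohex-3-en-1-ol
Product: 16 (1R,3S)-3-[(3E)-5-(TBDPSO)-3-methylpent-3-en-1-yl]-2,2-dimethyl-4-methylidenecyclohexan-1-ol, via sulfonylhydrazine adduct 14 (not isolated), via allylic diazene 15 (not isolated)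
Conditions: PPh3, DEAD, 2-nitrobenzenesulfonohydrazide, THF, −30 °C; then 23 °C
Reagents that add atoms: none
Why: Mitsunobu displacement of the primary allylic hydroxyl by the sulfonylhydrazide (the neopentyl secondary alcohol is inert), loss of sulfinic acid to the monoalkyl diazene and retro-ene loss of N2 (reductive 1,3-transposition) should move the double bond to the exocyclic position and deliver hydrogen suprafacially to C1, axially on the face anti to the pseudoaxial C2 methyl of the half-chair with the C3 hydroxyl equatorial, which sets (S) at C1 with the side chain cis to the hydroxyl.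

Step 10
Reactants: 16 (1R,3S)-3-[(3E)-5-(TBDPSO)-3-methylpent-3-en-1-yl]-2,2-dimethyl-4-methylidenecyclohexan-1-ol
Product: 17 (1R,3S)-3-[(3E)-5-hydroxy-3-methylpent-3-en-1-yl]-2,2-dimethyl-4-methylidenecyclohexan-1-ol
Conditions: n-Bu4NF, THF, 0 → 23 °C
Reagents that add atoms: none
Why: Fluoride-mediated desilylation should free the primary allylic alcohol without affecting the stereocentres or the exocyclic olefin.

Step 11
Reactants: 17 (1R,3S)-3-[(3E)-5-hydroxy-3-methylpent-3-en-1-yl]-2,2-dimethyl-4-methylidenecyclohexan-1-ol; 18 isofraxidin (7-hydroxy-6,8-dimethoxy-2H-chromen-2-one)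
Product: 19 7-({(2E)-5-[(1S,3R)-3-hydroxy-2,2-dimethyl-6-methylidenecyclohexyl]-3-methylpent-2-en-1-yl}oxy)-6,8-dimethoxy-2H-chromen-2-one
Conditions: PPh3, DIAD, THF, 0 → 23 °C
Reagents that add atoms: none
Why: Mitsunobu etherification should alkylate the acidic coumarin phenol with the activated primary allylic alcohol in an SN2 sense without allylic transposition, while the hindered secondary C3 hydroxyl does not react, so no protecting group is needed.

**Compound list**
1 | methyl 4-methyl-3-oxopentanoate | COC(=O)CC(=O)C(C)C | starting material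
2 | acrolein (prop-2-enal) | C=CC=O | starting material
3 | methyl 4-methyl-3-oxo-2-(3-oxopropyl)pentanoate (racemic, not isolated) | COC(=O)C(CCC=O)C(=O)C(C)C | intermediate
4 | methyl 4-hydroxy-3,3-dimethyl-2-oxocyclohexane-1-carboxylate (racemic, diastereomer mixture) | COC(=O)C1CCC(O)C(C)(C)C1=O | intermediate
5 | methyl 4-hydroxy-3,3-dimethyl-2-{[(trifluoromethyl)sulfonyl]oxy}cyclohex-1-ene-1-carboxylate (racemic) | COC(=O)C1=C(OS(=O)(=O)C(F)(F)F)C(C)(C)C(O)CC1 | intermediate
6 | methyl 3,3-dimethyl-4-oxo-2-{[(trifluoromethyl)sulfonyl]oxy}cyclohex-1-ene-1-carboxylate | COC(=O)C1=C(OS(=O)(=O)C(F)(F)F)C(C)(C)C(=O)CC1 | intermediate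
7 | methyl (4R)-4-hydroxy-3,3-dimethyl-2-{[(trifluoromethyl)sulfonyl]oxy}cyclohex-1-ene-1-carboxylate | COC(=O)C1=C(OS(=O)(=O)C(F)(F)F)C(C)(C)[C@H](O)CC1 | intermediate
8 | (2E)-3-methylpent-2-en-4-yn-1-ol | C#C/C(C)=C/CO | starting material
9 | tert-butyl{[(2E)-3-methylpent-2-en-4-yn-1-yl]oxy}diphenylsilane | C#C/C(C)=C/CO[Si](c1ccccc1)(c1ccccc1)C(C)(C)C | intermediate
10 | tert-butyl{[(2E)-3-methylpenta-2,4-dien-1-yl]oxy}diphenylsilane | C=C/C(C)=C/CO[Si](c1ccccc1)(c1ccccc1)C(C)(C)C | intermediate
11 | 9-[(3E)-5-(TBDPSO)-3-methylpent-3-en-1-yl]-9-borabicyclo[3.3.1]nonane (not isolated) | B1(CC/C(C)=C/CO[Si](c2ccccc2)(c2ccccc2)C(C)(C)C)C2CCCC1CCC2 | intermediate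
12 | methyl (4R)-2-[(3E)-5-(TBDPSO)-3-methylpent-3-en-1-yl]-4-hydroxy-3,3-dimethylcyclohex-1-ene-1-carboxylate | COC(=O)C1=C(CC/C(C)=C/CO[Si](c2ccccc2)(c2ccccc2)C(C)(C)C)C(C)(C)[C@H](O)CC1 | intermediate
13 | (1R)-3-[(3E)-5-(TBDPSO)-3-methylpent-3-en-1-yl]-4-(hydroxymethyl)-2,2-dimethylcyclohex-3-en-1-ol | OCC1=C(CC/C(C)=C/CO[Si](c2ccccc2)(c2ccccc2)C(C)(C)C)C(C)(C)[C@H](O)CC1 | intermediate
14 | N-({(4R)-2-[(3E)-5-(TBDPSO)-3-methylpent-3-en-1-yl]-4-hydroxy-3,3-dimethylcyclohex-1-en-1-yl}methyl)-2-nitrobenzenesulfonohydrazide (not isolated) | NN(CC1=C(CC/C(C)=C/CO[Si](c2ccccc2)(c2ccccc2)C(C)(C)C)C(C)(C)[C@H](O)CC1)S(=O)(=O)c1ccccc1[N+](=O)[O-] | intermediate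
15 | (1R)-3-[(3E)-5-(TBDPSO)-3-methylpent-3-en-1-yl]-4-(diazenylmethyl)-2,2-dimethylcyclohex-3-en-1-ol (not isolated) | N=NCC1=C(CC/C(C)=C/CO[Si](c2ccccc2)(c2ccccc2)C(C)(C)C)C(C)(C)[C@H](O)CC1 | intermediate
16 | (1R,3S)-3-[(3E)-5-(TBDPSO)-3-methylpent-3-en-1-yl]-2,2-dimethyl-4-methylidenecyclohexan-1-ol | C=C1CC[C@@H](O)C(C)(C)[C@H]1CC/C(C)=C/CO[Si](c1ccccc1)(c1ccccc1)C(C)(C)C | intermediate
17 | (1R,3S)-3-[(3E)-5-hydroxy-3-methylpent-3-en-1-yl]-2,2-dimethyl-4-methylidenecyclohexan-1-ol | C=C1CC[C@@H](O)C(C)(C)[C@H]1CC/C(C)=C/CO | intermediate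
18 | isofraxidin (7-hydroxy-6,8-dimethoxy-2H-chromen-2-one) | COc1cc2ccc(=O)oc2c(OC)c1O | starting material
19 | 7-({(2E)-5-[(1S,3R)-3-hydroxy-2,2-dimethyl-6-methylidenecyclohexyl]-3-methylpent-2-en-1-yl}oxy)-6,8-dimethoxy-2H-chromen-2-one | C=C1CC[C@@H](O)C(C)(C)[C@H]1CC/C(C)=C/COc1c(OC)cc2ccc(=O)oc2c1OC | target

**Count**
Total steps: 11. Longest linear sequence: 9 steps (steps 1, 2, 3, 4, 7, 8, 9, 10, 11).

**Steps most likely to fail**

Step 1. What may go wrong: the still acidic adduct 3 may add a second acrolein, acrolein may oligomerise, and the aldol closure at the tertiary carbon may stay incomplete. The fallback sets out from 1 and comes back at 4. It replaces the conjugate addition to free acrolein by an SN2 alkylation with a masked aldehyde. Compound 1 is alkylated at its α-carbon with 2-(2-bromoethyl)-1,3-dioxolane (NaH, NaI cat., DMF, 60 °C) to give methyl 2-[2-(1,3-dioxolan-2-yl)ethyl]-4-methyl-3-oxopentanoate F1. Aqueous HCl in THF then unmasks the aldehyde (3) and closes the aldol in the same acid medium to 4.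

Step 7. What may go wrong: transmetalation and coupling may be slow at the tetrasubstituted triflate carbon next to quaternary C2, so the triflate may hydrolyse in aqueous base or the alkylborane may decompose; the diene may also be hydroborated more than once. The fallback sets out from 11 (made from 10 as in step 7) and from 7, and comes back at 12. It replaces the boron-to-palladium manifold by an iron-catalysed alkyl Grignard–enol triflate coupling, which changes the nucleophile, the catalyst metal and the mechanism. Borane 11 is iodinated (I2, NaOMe, THF/MeOH, 0 °C) to tert-butyl{[(2E)-5-iodo-3-methylpent-2-en-1-yl]oxy}diphenylsilane F2. Magnesium in THF converts F2 to the Grignard reagent {(3E)-5-(TBDPSO)-3-methylpent-3-en-1-yl}(iodo)magnesium F3. Compound 7 is treated with one equivalent of MeMgCl to give the chloromagnesium alkoxide of 7, F4. F4 and F3 are coupled with Fe(acac)3 (5 mol %) in THF/N-methylpyrrolidone at −30 °C, and aqueous work-up gives 12.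

Step 9. What may go wrong: facial selectivity in the hydrogen transfer to C1 may be poor, or the Mitsunobu N-alkylation at the congested allylic position may lag behind decomposition of the sulfonylhydrazide. The fallback sets out from 13 and comes back at 16. It replaces the diazene retro-ene by a palladium-catalysed formate hydrogenolysis. The primary allylic hydroxyl of 13 is formylated chemoselectively (acetic formic anhydride, pyridine, −20 °C) to {(4R)-2-[(3E)-5-(TBDPSO)-3-methylpent-3-en-1-yl]-4-hydroxy-3,3-dimethylcyclohex-1-en-1-yl}methyl formate F5. Pd(OAc)2 (5 mol %) and n-Bu3P in THF at 23–60 °C then form a π-allylpalladium formate, which loses CO2 and passes hydride from the metal to the more substituted terminus C1. The bulky metal fragment should sit on the face anti to the pseudoaxial C2 methyl and so discriminate the two faces more strongly than the small diazene, giving 16.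

**Further compounds**
F1 | step 1 | methyl 2-[2-(1,3-dioxolan-2-yl)ethyl]-4-methyl-3-oxopentanoate | COC(=O)C(CCC1OCCO1)C(=O)C(C)C
F2 | step 7 | tert-butyl{[(2E)-5-iodo-3-methylpent-2-en-1-yl]oxy}diphenylsilane | ICC/C(C)=C/CO[Si](c1ccccc1)(c1ccccc1)C(C)(C)C
F3 | step 7 | {(3E)-5-(TBDPSO)-3-methylpent-3-en-1-yl}(iodo)magnesium | I[Mg]CC/C(C)=C/CO[Si](c1ccccc1)(c1ccccc1)C(C)(C)C
F4 | step 7 | chloromagnesium (1R)-4-(methoxycarbonyl)-2,2-dimethyl-3-{[(trifluoromethyl)sulfonyl]oxy}cyclohex-3-en-1-olate | COC(=O)C1=C(OS(=O)(=O)C(F)(F)F)C(C)(C)[C@H](O[Mg]Cl)CC1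
F5 | step 9 | {(4R)-2-[(3E)-5-(TBDPSO)-3-methylpent-3-en-1-yl]-4-hydroxy-3,3-dimethylcyclohex-1-en-1-yl}methyl formate | O=COCC1=C(CC/C(C)=C/CO[Si](c2ccccc2)(c2ccccc2)C(C)(C)C)C(C)(C)[C@H](O)CC1
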